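**Retrosynthetic overview**
- Last bonds: the C8–O ester (to (E)-N-methylurocanic acid, made by a Doebner condensation) and the C2–C3 single bond (conjugate reduction of a C2=C3 enoate, C3 then equilibrated).
- Key disconnection: C1–C10 and C13–C14 (Diels–Alder) together with C2=C3 (Knoevenagel) are formed in one pot from a monocyclic hemiketal β-keto ester that carries the diene, plus (E)-4-methylpent-2-enal.
- The hemiketal (C3–C4) comes from methyl acetate enolate addition to a butenolide; the butenolide (C7–C8, both oxygenated stereocentres) comes from an asymmetric vinylogous Mukaiyama aldol of a silyloxyfuran (from α-angelica lactone) with a dienal (from β-ocimene).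
- Ring order: the five-membered oxygen ring first (furanone, later the bridging dihydrofuran hemiketal), then the cyclohexene and the ten-membered carbocycle in the same operation; the imidazole is bought preformed.

Numbering: locants C1–C14 are the sarcodictyin positions (ring A = C1, C10, C11, C12, C13, C14; ten-membered ring = C1–C10; oxygen bridge C4–O–C7; ester carbon on C3).
Assumption: C3 can epimerise through the ring-opened β-keto ester, and the (3R) configuration of the target is taken to be the thermodynamically preferred one.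

**Step 1**
Reactants: 1 α-angelica lactone (5-methylfuran-2(3H)-one)
Product: 2 2-methyl-5-(trimethylsilyloxy)furan
Conditions: TMSCl, Et3N, MeCN, 0 °C → rt; filter, distil
Reagents that add atoms: chlorotrimethylsilane C[Si](C)(C)Cl
Why: O-silylation of the amine-generated furanolate (soft enolisation of the lactone) gives the aromatic 2-silyloxyfuran; no stereocentre is formed.

**Step 2**
Reactants: 3 (E)-β-ocimene ((3E)-3,7-dimethylocta-1,3,6-triene)
Product: 5 (3E)-4-methylhexa-3,5-dienal, via ozonide 4 (not isolated)
Conditions: O3 (1.0 equiv), CH2Cl2, −78 °C, Sudan Red 7B end-point; then Me2S, −78 °C → rt; used at once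
Reagents that add atoms: ozone [O-][O+]=O
Why: Chemoselective ozonolysis with reductive work-up: ozone attacks the isolated, electron-rich trisubstituted alkene faster than the conjugated diene, and the (E)-diene geometry is untouched.

**Step 3**
Reactants: 5 (3E)-4-methylhexa-3,5-dienal; 2 2-methyl-5-(trimethylsilyloxy)furan
Product: 7 (5S)-5-[(1S,3E)-1-hydroxy-4-methylhexa-3,5-dien-1-yl]-5-methylfuran-2(5H)-one, via silyl ether 6 (not isolated)
Conditions: Ti(OiPr)4 (20 mol%), (R)-BINOL (20 mol%), Et2O, −20 °C; then 1 M HCl, THF, 0 °C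
Reagents that add atoms: none
Why: Catalytic asymmetric vinylogous Mukaiyama aldol: the (R)-BINOL–titanium Lewis acid is expected to direct the γ-carbon of the silyloxyfuran to the Re face of the aldehyde through an open, threo-selective transition state, setting the carbinol (C8, S) and the quaternary centre (C7, S) together, and the transferred silyl group is removed on acidic work-up.

**Step 4**
Reactants: 7 (5S)-5-[(1S,3E)-1-hydroxy-4-methylhexa-3,5-dien-1-yl]-5-methylfuran-2(5H)-one
Product: 8 methyl 2-[(5S)-2-hydroxy-5-[(1S,3E)-1-hydroxy-4-methylhexa-3,5-dien-1-yl]-5-methyl-2,5-dihydrofuran-2-yl]acetate (hemiketal carbon as equilibrating anomers)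
Conditions: MeOAc, LiN(iPr)2, THF, −78 °C; CeCl3, −78 °C; then 7, −78 → −40 °C; aq. NH4Cl
Reagents that add atoms: methyl acetate CC(=O)OC
Why: Claisen-type 1,2-addition of the cerium ester enolate to the lactone carbonyl stops at the cyclic hemiketal (the ring-closed form of the (Z)-γ-hydroxy-enone β-keto ester); the β-carbon is shielded by the adjacent quaternary centre and the weakly basic cerium enolate avoids Michael addition and retro-aldol, so C7 and C8 are untouched.

**Step 5**
Reactants: 8 methyl 2-[(5S)-2-hydroxy-5-[(1S,3E)-1-hydroxy-4-methylhexa-3,5-dien-1-yl]-5-methyl-2,5-dihydrofuran-2-yl]acetate; 9 (2E)-4-methylpent-2-enal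
Product: 12 tricyclic C2=C3 enoate diol (8-O-deacyl-2,3-didehydro target; CO2Me trans to C1), via Diels–Alder aldehyde 10 (not isolated), via lactol 11 (not isolated)
Conditions: (5S)-5-benzyl-2,2,3-trimethylimidazolidin-4-one·HClO4 (first-generation MacMillan catalyst, 20 mol%), 9 (1.2 equiv), MeCN/H2O 19:1, −10 °C → rt; then dilute with MeCN to 2 mM, piperidine/AcOH (30 mol%), 50 °C
Reagents that add atoms: none
Why: Proposed new method: the imidazolidinium salt turns 9 into an (E)-iminium ion whose β-carbon Re face is open (the benzyl group shields the other face), the (E)-diene of 8 adds endo through its unsubstituted terminus (sterics and the 1-alkyl ortho preference outweigh the 2-methyl effect) to set C1, C10 and C14 (1,10-cis, isopropyl trans), the aldehyde rests as the C8 lactol, and on dilution the amine salt condenses it with the β-keto ester tautomer of the hemiketal to close the ten-membered ring, re-closure of the hemiketal fixing C4 with C3 and C8 cis on the dihydrofuran; the closest known reactions are the iminium-catalysed enantioselective Diels–Alder reaction of β-alkyl enals and the amine-catalysed Knoevenagel condensation of lactols with 1,3-dicarbonyl compounds.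

**Step 6**
Reactants: 12 tricyclic C2=C3 enoate diol
Product: 13 8-O-deacyl target ((1R,3R,4R,7S,8S,10R,14R) diol with CO2Me on C3)
Conditions: Cu(OAc)2 (5 mol%), 1,2-bis(diphenylphosphino)benzene (5 mol%), (EtO)2MeSiH, t-BuOH, toluene, rt; then DBU (0.2 equiv), THF, rt
Reagents that add atoms: none
Why: Ligated copper hydride conjugate reduction (Stryker-type) attacks only the α,β-unsaturated ester while the isolated C5=C6 and C11=C12 alkenes are inert, C3 is set by protonation and is then equilibrated with DBU through the ring-opened β-keto ester to the (3R) epimer.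

**Step 7**
Reactants: 14 1-methyl-1H-imidazole-4-carbaldehyde; 15 malonic acid
Product: 17 (2E)-3-(1-methyl-1H-imidazol-4-yl)prop-2-enoic acid, via ylidenemalonic acid 16 (not isolated)
Conditions: pyridine, piperidine (cat.), 100 °C
Reagents that add atoms: none
Why: Knoevenagel–Doebner condensation with decarboxylation gives the thermodynamically favoured (E)-acrylic acid; no stereocentre is formed.

**Step 8**
Reactants: 13 8-O-deacyl target; 17 (2E)-3-(1-methyl-1H-imidazol-4-yl)prop-2-enoic acid
Product: 19 CNP0113846.1, via mixed anhydride 18 (not isolated)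
Conditions: 17, 2,4,6-Cl3C6H2COCl, Et3N, THF, rt; then 13, DMAP, toluene, 40 °C
Reagents that add atoms: none
Why: Yamaguchi esterification: the DMAP-activated mixed anhydride acylates the secondary C8 hydroxyl in preference to the hindered tertiary hemiketal hydroxyl, no stereocentre is touched and the (E)-alkene of the acid is retained.

**Compound list**
1 | α-angelica lactone (5-methylfuran-2(3H)-one) | CC1=CCC(=O)O1 | starting material
2 | 2-methyl-5-(trimethylsilyloxy)furan | Cc1ccc(O[Si](C)(C)C)o1 | intermediate
3 | (E)-β-ocimene ((3E)-3,7-dimethylocta-1,3,6-triene) | C=C/C(C)=C/CC=C(C)C | starting material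
4 | ozonide: 3,3-dimethyl-5-[(2E)-3-methylpenta-2,4-dien-1-yl]-1,2,4-trioxolane (racemic at C5) | C=C/C(C)=C/CC1OOC(C)(C)O1 | intermediate
5 | (3E)-4-methylhexa-3,5-dienal | O=CC/C=C(C)/C=C | intermediate
6 | silyl ether: (5S)-5-methyl-5-[(1S,3E)-4-methyl-1-(trimethylsilyloxy)hexa-3,5-dien-1-yl]furan-2(5H)-one | C=C/C(C)=C/C[C@H](O[Si](C)(C)C)[C@]1(C)C=CC(=O)O1 | intermediate
7 | (5S)-5-[(1S,3E)-1-hydroxy-4-methylhexa-3,5-dien-1-yl]-5-methylfuran-2(5H)-one | C=C/C(C)=C/C[C@H](O)[C@]1(C)C=CC(=O)O1 | intermediate
8 | methyl 2-[(5S)-2-hydroxy-5-[(1S,3E)-1-hydroxy-4-methylhexa-3,5-dien-1-yl]-5-methyl-2,5-dihydrofuran-2-yl]acetate (hemiketal carbon left undefined: equilibrating anomers) | C=C/C(C)=C/C[C@H](O)[C@]1(C)C=CC(O)(CC(=O)OC)O1 | intermediate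
9 | (2E)-4-methylpent-2-enal | CC(C)/C=C/C=O | starting material
10 | Diels–Alder aldehyde: methyl 2-[(5S)-5-[(1S)-2-[(1R,5R,6R)-6-formyl-2-methyl-5-(propan-2-yl)cyclohex-2-en-1-yl]-1-hydroxyethyl]-2-hydroxy-5-methyl-2,5-dihydrofuran-2-yl]acetate | O=C[C@@H]1[C@@H](C(C)C)CC=C(C)[C@@H]1C[C@H](O)[C@]2(C)C=CC(O)(CC(=O)OC)O2 | intermediate
11 | lactol of 10 (C8 hydroxyl closed on the formyl carbon; 1-hydroxy-5-methyl-8-isopropyl-3,4,4a,7,8,8a-hexahydro-1H-isochromene, (3S,4aR,8R,8aR), carrying the hemiketal acetate ring at C3; lactol carbon undefined) | OC1O[C@H]([C@]2(C)C=CC(O)(CC(=O)OC)O2)C[C@H]3C(C)=CC[C@H](C(C)C)[C@@H]13 | intermediate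
12 | tricyclic C2=C3 enoate diol: CO2Me on C3 and trans to C1 across C2=C3, hemiketal OH on C4, OH on C8, C4–O–C7 bridge, C5=C6 and C11=C12 alkenes; C1, C4, C7, C8, C10, C14 arranged as in the target | COC(=O)/C1=C/[C@@H]2[C@@H](C(C)C)CC=C(C)[C@@H]2C[C@H](O)[C@]2(C)C=C[C@@]1(O)O2 | intermediate
13 | 8-O-deacyl target: (1R,3R,4R,7S,8S,10R,14R) diol, otherwise identical to the target | COC(=O)[C@@H]1C[C@@H]2[C@@H](C(C)C)CC=C(C)[C@@H]2C[C@H](O)[C@]2(C)C=C[C@@]1(O)O2 | intermediate
14 | 1-methyl-1H-imidazole-4-carbaldehyde | Cn1cnc(C=O)c1 | starting material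
15 | malonic acid | OC(=O)CC(=O)O | starting material
16 | 2-[(1-methyl-1H-imidazol-4-yl)methylidene]propanedioic acid | Cn1cnc(C=C(C(=O)O)C(=O)O)c1 | intermediate
17 | (2E)-3-(1-methyl-1H-imidazol-4-yl)prop-2-enoic acid | Cn1cnc(/C=C/C(=O)O)c1 | intermediate
18 | mixed anhydride of 17 with 2,4,6-trichlorobenzoic acid | Cn1cnc(/C=C/C(=O)OC(=O)c2c(Cl)cc(Cl)cc2Cl)c1 | intermediate
19 | CNP0113846.1: 8-O-[(2E)-3-(1-methyl-1H-imidazol-4-yl)prop-2-enoyl] ester of 13, (1R,3R,4R,7S,8S,10R,14R) | COC(=O)[C@@H]1C[C@@H]2[C@@H](C(C)C)CC=C(C)[C@@H]2C[C@H](OC(=O)/C=C/c2cn(C)cn2)[C@]2(C)C=C[C@@]1(O)O2 | target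

**Step count and risks**
Total steps: 8. Longest linear sequence: 6 (steps 2, 3, 4, 5, 6, 8).

Steps most likely to fail:

- **Step 5.** The β-branched enal may add slowly or with imperfect regiochemistry to the 1,2-disubstituted diene. The enal may also condense intermolecularly with the β-keto ester before the cycloaddition. The ten-membered Knoevenagel closure may lose to oligomerisation. Fallback: decouple the two ring closures; it sets out from 7 and comes back at 12. Compounds 7 and 9 are combined under the same imidazolidinium catalysis before any β-keto ester is present, so only the Diels–Alder reaction and lactolisation can occur and excess enal is tolerated; this gives lactol butenolide F1, where regioisomers can be removed. The cerium enolate of methyl acetate then adds to the butenolide carbonyl of F1 (lactol carried as its alkoxide at −78 °C) to give 11 as an isolated compound. Slow addition of 11 to piperidinium acetate in hot MeCN closes the ring to 12.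

- **Step 3.** The skipped dienal is prone to conjugation, and the sense and level of induction with a 5-methyl silyloxyfuran are not assured. Fallback: chiral-pool control instead of catalysis; it sets out from 5 and comes back at 7. The lithium enolate of commercial (2S,5S)-2-tert-butyl-5-methyl-1,3-dioxolan-4-one (L-lactic acid derived) adds to 5. The aldehyde enters anti to the tert-butyl group, which fixes the quaternary centre by self-regeneration of the stereocentre, and the product is aldol dioxolanone F2 (C8 epimer removed by chromatography). Reduction with (iBu)2AlH at −78 °C gives dioxolanol F3. Z-selective Horner–Wadsworth–Emmons olefination with methyl bis(2,2,2-trifluoroethoxy)phosphorylacetate (KN(SiMe3)2, 18-crown-6) on its ring-opened α-hydroxy aldehyde gives Z-hydroxy enoate F4, which lactonises to 7.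

- **Step 6.** The hindered enoate next to the hemiketal may resist copper hydride or over-reduce through the ring-opened enone, and the C3 outcome rests on the equilibration. Fallback: organocatalytic transfer hydrogenation through the ring-opened tautomer; it sets out from 12, comes back at 13 and makes no new compound (F0). Compound 12 is heated with Hantzsch ester (diethyl 2,6-dimethyl-1,4-dihydropyridine-3,5-dicarboxylate) and catalytic piperidinium acetate in toluene. Only the alkylidene β-keto ester tautomer accepts hydride at C2, and re-closure of the hemiketal with equilibration at C3 gives 13.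

**Further compounds**
F1 | step 5 | lactol butenolide: (5S)-5-[(3S,4aR,8R,8aR)-1-hydroxy-5-methyl-8-(propan-2-yl)-3,4,4a,7,8,8a-hexahydro-1H-isochromen-3-yl]-5-methylfuran-2(5H)-one | OC1O[C@H]([C@]2(C)C=CC(=O)O2)C[C@H]3C(C)=CC[C@H](C(C)C)[C@@H]13
F2 | step 3 | aldol dioxolanone: 2-tert-butyl-5-[(1S,3E)-1-hydroxy-4-methylhexa-3,5-dien-1-yl]-5-methyl-1,3-dioxolan-4-one (tert-butyl cis to methyl) | C=C/C(C)=C/C[C@H](O)[C@@]1(C)O[C@H](C(C)(C)C)OC1=O
F3 | step 3 | dioxolanol: 2-tert-butyl-5-[(1S,3E)-1-hydroxy-4-methylhexa-3,5-dien-1-yl]-5-methyl-1,3-dioxolan-4-ol | C=C/C(C)=C/C[C@H](O)[C@@]1(C)O[C@H](C(C)(C)C)OC1O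
F4 | step 3 | Z-hydroxy enoate: methyl (2Z,4S,5S,7E)-4,5-dihydroxy-4,8-dimethyldeca-2,7,9-trienoate | C=C/C(C)=C/C[C@H](O)[C@@](C)(O)/C=C\C(=O)OC
F0 | step 6 | none | none
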